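(The runs were computed from invented constants, noise included.)

If left-handed substrate and right-handed substrate never exchange, the faster hand runs down first and the product's excess sinks as the run goes on. If they exchange at once, the excess holds. Ana and Ben dispute which picture fits this flask.

common to all: racemization catalyst 13 µM

| flask | left-handed substrate | right-handed substrate | partner | added ligand | remark | time |
|---|---|---|---|---|---|---|
| Monday's | 10 mM | 10 mM | 30 mM | 20 µM | run made earlier |  |
| Sunday's | 10 mM | 10 mM | 30 mM | 45 µM | run made earlier |  |
| Tuesday's | 5 mM | 5 mM | 30 mM | 30 µM | run made earlier |  |
| flask | 10 mM | 10 mM | 30.0 mM | 30 µM |  | 10 h |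

| run | time / h | left-handed product / % | right-handed product / % |
|---|---|---|---|
| Monday's | 0.833 | 5 | 2 |
| Monday's | 2.00 | 7 | 3 |
| Monday's | 4.00 | 13 | 7 |
| Monday's | 6.00 | 19 | 8 |
| Sunday's | 0.833 | 4 | 3 |
| Sunday's | 2.00 | 9 | 2 |
| Sunday's | 4.00 | 12 | 5 |
| Sunday's | 6.00 | 21 | 9 |
| Tuesday's | 1.50 | 3 | 3 |
| Tuesday's | 3.00 | 12 | 5 |
| Tuesday's | 5.00 | 21 | 4 |
| Tuesday's | 6.00 | 19 | 6 |

(standard deviation of a reading: 1.5 percentage points)

- partner is single-handed; left-handed substrate and right-handed substrate are mirror images of each other, charged as a racemate, each of them at the stated concentration
- an excess is below zero if the other one leads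
- the handed part of partner does not stay in what it makes, so the products of the two hands are mirror images too

* left-handed product and right-handed product together, in percent of the left-handed substrate and right-handed substrate charged together, at 10 h
* excess of left-handed product over right-handed product in the product at 10 h
* whether the exchange between left-handed substrate and right-handed substrate keeps pace with the reaction: how far the product's excess at 10 h gets from its value without exchange to its value with instant exchange (above 80% keeps pace, below 20% hardly takes part, else lags behind)

Summed over the earlier runs, left-handed product over right-handed product reads 2.54. Both take this reading as s, the selectivity factor: the rate constant of the left-handed hand over that of the right-handed hand.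

Ana holds that exchange is instant, so the excess stays at (s−1)/(s+1), which is 43.6%. Her support is the pooled excess at 6.00 h, which reads 43.9%.

Ben holds that there is no exchange. Sunday's run has 45 µM of added ligand against 20 µM in Monday's, yet their excesses at 6.00 h read 40.0% and 40.7%. He replaces the falling curve by one mean constant. The pooled total at 6.00 h is 27.3%, so k, the mean first-order constant, is 0.0532 h⁻¹. Split by s, the hands get 0.0764 h⁻¹ and 0.0300 h⁻¹.

Put back at 6.00 h, these give 26.6%, a gap of 0.7 percentage points from the mean. With a scatter of 1.5 points on each reading, the excesses cannot part the two views.

I side with Ben. At 10 h his constants leave 46.6% and 74.1% of each hand's charge, so I commit to 39.6% with an excess of 34.7%. His rule also gives a test. Both hands meet the same partner, so without exchange the left-handed remnant equals the right-handed remnant raised to the power s.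

The forecast, which differs from my reckoning, says 42%, 45% and lags behind, noting that “The data barely separate the two limits”.

The flask gives 38.7% with an excess of 34.9%, and the exchange hardly takes part, getting 2.7% of the way.

    left-handed substrate + racemization catalyst ⇌ right-handed substrate + racemization catalyst, rate k1*[racemization catalyst]*[left-handed substrate] forward; the back reaction follows from the equilibrium constant (k = 170 M⁻¹ min⁻¹)
    racemization catalyst → spent catalyst (k = 0.00540 min⁻¹)
    partner + right-handed substrate → right-handed product (k = 0.0190 M⁻¹ min⁻¹)
    partner + left-handed substrate → left-handed product (k = 0.0480 M⁻¹ min⁻¹)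
    racemization catalyst + added ligand ⇌ idle complex, settled at all times (K = 1.60 × 10⁶ M⁻¹)

Ana's number stands close in the flask while little has reacted: after 1.00 h, with 5.71% reacted, the excess stood at 42.3% against her 43.6%, but Ben's constants give 42.7% there, so that nearness does not favour her. At 10 h right-handed substrate keeps 74% of its charge, so the rule gives 46.5% for left-handed substrate, and the flask holds 48%. In the neighbour with 120 mM of partner, right-handed substrate keeps 28%, the rule gives 4.05%, and left-handed substrate stands at 4.7%.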